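## Retrosynthetic overview

1. The ester C–O bond is made last, by Mitsunobu union of (2R,3S,4S)-lariciresinol with unprotected p-coumaric acid; lariciresinol comes from the matching tetrahydrofuran-3-carboxylic acid by borane reduction.
2. That acid comes from a cis-fused 3,6-diaryl-furo[3,4-c]furan-1-one by hydrogenolysis of the benzylic lactone C–O bond: the lactone CH(aryl)–O becomes the C4 benzyl group, the lactone C=O becomes the C3 carboxyl, and both O-benzyl groups are lost in the same operation.
3. Key disconnection: the tetrahydrofuran bonds C5–C4 and C2–C3 are made together by a (3+2) cycloaddition of the non-stabilised carbonyl ylide ArCH=O(+)–CH2(−) (ring atoms C2, O1, C5; from O-benzylvanillin) to the C=C of (R)-5-aryl-furan-2(5H)-one (ring atoms C3, C4; from the same aldehyde by asymmetric alkynylation and semihydrogenation).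
4. Enabling feature: in the tetrahydrofuran ring, C5 is an unsubstituted CH2 and C2 a benzylic CH, both flanking O1, which is the C–O–C skeleton of an aldehyde-derived carbonyl ylide; C3 and C4 carry cis one-carbon branches (CH2O and CH2Ar) that are the lactone C=O and the benzylic C–O of a γ-aryl butenolide at a higher oxidation level.
5. Ring order: the temporary butenolide ring first, then the tetrahydrofuran ring (the only ring of the target, three stereocentres set at once), then the lactone ring is opened again.

Key step: step 4

Assumption: the zinc catalyst from (R,R)-ProPhenol is taken to deliver the (S)-configured propargylic alcohol of step 2; if the sense of induction is the opposite, the (S,S)-ligand is used and nothing else changes.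

## Route

Step 1
Reactants: 1 4-(benzyloxy)-3-methoxybenzaldehyde; 2 (trimethylsilyl)methanol
Product: 3 1-(benzyloxy)-4-{bis[(trimethylsilyl)methoxy]methyl}-2-methoxybenzene
Conditions: 2 (3 equiv), PPTS (cat.), benzene, reflux, azeotropic removal of water
Reagents that add atoms: none
Why: Acid-catalysed acetalisation of the aryl aldehyde with two equivalents of the primary alcohol, driven by water removal; no stereocentre is formed and the C–Si bonds tolerate the mild acid.

Step 2
Reactants: 1 4-(benzyloxy)-3-methoxybenzaldehyde; 4 methyl propiolate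
Product: 5 methyl (S)-4-[4-(benzyloxy)-3-methoxyphenyl]-4-hydroxybut-2-ynoate
Conditions: 4 (3 equiv), Me2Zn (3 equiv), (R,R)-ProPhenol (10 mol%), Ph3P=O (20 mol%), toluene, 4 °C; aq. NH4Cl
Reagents that add atoms: none
Why: Catalytic enantioselective alkynylation of an aldehyde: Me2Zn deprotonates the propiolate and the alkynylzinc adds to the aldehyde inside the dinuclear zinc–ProPhenol pocket, which selects one aldehyde face and so sets the (S)-carbinol.

Step 3
Reactants: 5 methyl (S)-4-[4-(benzyloxy)-3-methoxyphenyl]-4-hydroxybut-2-ynoate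
Product: 7 (R)-5-[4-(benzyloxy)-3-methoxyphenyl]furan-2(5H)-one, via Z-hydroxy enoate 6 (not isolated)
Conditions: H2 (1 atm), Pd/CaCO3 poisoned with Pb(OAc)2, quinoline (cat.), EtOAc, rt; then PPTS (cat.), CH2Cl2, rt
Reagents that add atoms: none
Why: Lindlar semihydrogenation adds hydrogen syn to give the Z-γ-hydroxy enoate, which lactonises by intramolecular transesterification with loss of methanol; the carbinol centre is untouched (its descriptor changes from S to R only because the CIP ranks of the alkynyl and alkenyl carbons differ) and the benzyl ether survives the poisoned catalyst.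

Step 4
Reactants: 3 1-(benzyloxy)-4-{bis[(trimethylsilyl)methoxy]methyl}-2-methoxybenzene; 7 (R)-5-[4-(benzyloxy)-3-methoxyphenyl]furan-2(5H)-one
Product: 10 (3R,3aS,6R,6aR)-3,6-bis[4-(benzyloxy)-3-methoxyphenyl]tetrahydro-1H,3H-furo[3,4-c]furan-1-one, via α-chloro ether 8 (not isolated), via carbonyl ylide 9 (not isolated)
Conditions: 3 (2 equiv), AcCl, ZnBr2 (cat.), CH2Cl2, 0 °C → rt; then 7 (1 equiv), CsF, MeCN, 0 °C → rt
Reagents that add atoms: acetyl chloride, CC(=O)Cl (supplies the chlorine of intermediate 8; no atom of it remains in 10)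
Why: Fluoride attacks silicon of the α-chloro ether 8 (ion-paired as the aryl-stabilised oxocarbenium chloride) and 1,3-elimination of Me3SiF and chloride unmasks the non-stabilised carbonyl ylide 9, which adds across the C3=C4 bond of 7 in a concerted, suprafacial (3+2) cycloaddition of a four-electron dipole to a two-electron alkene. The closest known reaction type is the fluoride-induced, silicon-based 1,3-elimination of α-chloroalkyl (trimethylsilyl)methyl ethers to non-stabilised carbonyl ylides and their cycloaddition to acrylate-type alkenes to give tetrahydrofurans. The tetrahydrofuran ring (C3a, C4, O5, C6, C6a of 10) is closed by this intermolecular cycloaddition, both C–C bonds forming on one face of the ring-locked Z-alkene, so the new ring is necessarily cis-fused to the lactone. The absolute configuration at C3a and C6a follows from approach of the ylide to the face of 7 anti to its C5 aryl group (1,2-induction by the only stereocentre of 7), and C6 is set by the exo transition state of the E-ylide, which places the aryl group on the convex face, trans to the lactone carbonyl. The step needs regioselectivity (the unsubstituted, more nucleophilic CH2 terminus bonds to the enoate β-carbon and the hindered, cation-like ArCH terminus to the α-carbon beside the flat carbonyl, as the electron-rich aryl group and sterics both dictate), π-facial selectivity (secured by the γ-aryl group) and exo selectivity (the endo mode would force the aryl group into the concave face over the lactone). Deprotonation of the acidic γ-H of 7 should be held back because 8 is in excess and takes up fluoride at silicon faster than fluoride acts as a base.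

Step 5
Reactants: 10 (3R,3aS,6R,6aR)-3,6-bis[4-(benzyloxy)-3-methoxyphenyl]tetrahydro-1H,3H-furo[3,4-c]furan-1-one
Product: 11 (2R,3R,4S)-2-(4-hydroxy-3-methoxyphenyl)-4-(4-hydroxy-3-methoxybenzyl)tetrahydrofuran-3-carboxylic acid
Conditions: H2 (1 atm), 10% Pd/C, EtOAc/MeOH, rt, stopped after uptake of 3 equiv H2
Reagents that add atoms: none
Why: Benzylic hydrogenolysis on palladium cleaves the two aryl benzyl ethers and the lactone C3–O2 bond, whose carboxylate leaving group makes it far more labile than the dialkyl benzylic ether C6–O5 of the tetrahydrofuran; the lactone CH(aryl) becomes the C4 benzyl group, the C3 carboxylic acid is released, the lactone benzylic stereocentre is erased and the three ring stereocentres are untouched.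

Step 6
Reactants: 11 (2R,3R,4S)-2-(4-hydroxy-3-methoxyphenyl)-4-(4-hydroxy-3-methoxybenzyl)tetrahydrofuran-3-carboxylic acid
Product: 12 (2R,3S,4S)-lariciresinol, [(2R,3S,4S)-2-(4-hydroxy-3-methoxyphenyl)-4-(4-hydroxy-3-methoxybenzyl)tetrahydrofuran-3-yl]methanol
Conditions: BH3·THF (excess), THF, 0 °C → rt; MeOH, then aqueous work-up
Reagents that add atoms: none
Why: Chemoselective borane reduction of the carboxylic acid through its acyloxyborane to the primary alcohol; the phenols only form borate esters that are cleaved on work-up, and the α-stereocentre is not epimerised under these non-basic conditions.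

Step 7
Reactants: 12 (2R,3S,4S)-lariciresinol; 13 (E)-3-(4-hydroxyphenyl)prop-2-enoic acid (p-coumaric acid)
Product: 14 lariciresinol p-coumarate, [(2R,3S,4S)-2-(4-hydroxy-3-methoxyphenyl)-4-(4-hydroxy-3-methoxybenzyl)tetrahydrofuran-3-yl]methyl (E)-3-(4-hydroxyphenyl)prop-2-enoate
Conditions: PPh3, DIAD, THF, 0 °C → rt
Reagents that add atoms: none
Why: Mitsunobu esterification: the carboxylic acid, the most acidic partner, is the nucleophile that attacks the alkoxyphosphonium ion of the primary alcohol, so the free phenols of both partners should stay untouched, a chemoselectivity known for phenolic acids and phenolic alcohols; substitution occurs at the primary CH2, so no stereocentre is affected and the E-alkene is retained.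

## Compound list

1 | 4-(benzyloxy)-3-methoxybenzaldehyde | COc1cc(C=O)ccc1OCc1ccccc1 | starting material
2 | (trimethylsilyl)methanol | C[Si](C)(C)CO | starting material
3 | 1-(benzyloxy)-4-{bis[(trimethylsilyl)methoxy]methyl}-2-methoxybenzene | COc1cc(C(OC[Si](C)(C)C)OC[Si](C)(C)C)ccc1OCc1ccccc1 | intermediate
4 | methyl propiolate | COC(=O)C#C | starting material
5 | methyl (S)-4-[4-(benzyloxy)-3-methoxyphenyl]-4-hydroxybut-2-ynoate | COC(=O)C#C[C@@H](O)c1ccc(OCc2ccccc2)c(OC)c1 | intermediate
6 | methyl (R,Z)-4-[4-(benzyloxy)-3-methoxyphenyl]-4-hydroxybut-2-enoate (formed in the flask) | COC(=O)/C=C\[C@@H](O)c1ccc(OCc2ccccc2)c(OC)c1 | intermediate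
7 | (R)-5-[4-(benzyloxy)-3-methoxyphenyl]furan-2(5H)-one | O=C1O[C@@H](c2ccc(OCc3ccccc3)c(OC)c2)C=C1 | intermediate
8 | 1-(benzyloxy)-4-{chloro[(trimethylsilyl)methoxy]methyl}-2-methoxybenzene (racemic α-chloro ether, formed in the flask) | COc1cc(C(Cl)OC[Si](C)(C)C)ccc1OCc1ccccc1 | intermediate
9 | {[4-(benzyloxy)-3-methoxyphenyl]methylidene}oxonium methanide, the carbonyl ylide ArCH=O(+)–CH2(−) (formed in the flask) | COc1cc(C=[O+][CH2-])ccc1OCc1ccccc1 | intermediate
10 | (3R,3aS,6R,6aR)-3,6-bis[4-(benzyloxy)-3-methoxyphenyl]tetrahydro-1H,3H-furo[3,4-c]furan-1-one (cis-fused; C1 lactone C=O, O2, C3 lactone CH–aryl, C4 CH2, O5, C6 ether CH–aryl; both aryl groups exo) | O=C1O[C@@H](c2ccc(OCc3ccccc3)c(OC)c2)[C@@H]2CO[C@@H](c3ccc(OCc4ccccc4)c(OC)c3)[C@H]12 | intermediate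
11 | (2R,3R,4S)-2-(4-hydroxy-3-methoxyphenyl)-4-(4-hydroxy-3-methoxybenzyl)tetrahydrofuran-3-carboxylic acid | COc1cc(C[C@@H]2CO[C@@H](c3ccc(O)c(OC)c3)[C@@H]2C(=O)O)ccc1O | intermediate
12 | (2R,3S,4S)-lariciresinol, [(2R,3S,4S)-2-(4-hydroxy-3-methoxyphenyl)-4-(4-hydroxy-3-methoxybenzyl)tetrahydrofuran-3-yl]methanol | COc1cc(C[C@@H]2CO[C@@H](c3ccc(O)c(OC)c3)[C@@H]2CO)ccc1O | intermediate
13 | (E)-3-(4-hydroxyphenyl)prop-2-enoic acid (p-coumaric acid) | OC(=O)/C=C/c1ccc(O)cc1 | starting material
14 | lariciresinol p-coumarate, [(2R,3S,4S)-2-(4-hydroxy-3-methoxyphenyl)-4-(4-hydroxy-3-methoxybenzyl)tetrahydrofuran-3-yl]methyl (E)-3-(4-hydroxyphenyl)prop-2-enoate | COc1cc(C[C@@H]2CO[C@@H](c3ccc(O)c(OC)c3)[C@@H]2COC(=O)/C=C/c2ccc(O)cc2)ccc1O | target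

## Step count and risks

Total step count: 7. Longest linear sequence: 6 steps (1 → 5 → 7 → 10 → 11 → 12 → 14); step 1 is the side branch that feeds step 4.

Steps most likely to fail:

Step 4. Fluoride may act as a base on the γ-H of 7, causing racemisation or isomerisation to the β,γ-unsaturated lactone, in competition with ylide capture; the ylide may also collapse before it is trapped, and regio- or exo-control may be incomplete. The fallback sets out from 3 and returns at 11. Ylide 9 is generated from 3 as in step 4 but trapped with commercial (5R)-5-{[(1R,2S,5R)-2-isopropyl-5-methylcyclohexyl]oxy}furan-2(5H)-one, whose acetal γ-H is far less acidic and which is an established face-selective dipolarophile (approach anti to the menthyloxy group). This should give the menthyloxy lactone F1 with the same configuration at the ring-fusion carbons as in 10. Hydrolysis of the acetal with aqueous trifluoroacetic acid gives the hydroxy lactone F2. Addition of the aryl Grignard reagent F3 (from commercial 1-(benzyloxy)-4-bromo-2-methoxybenzene and Mg in THF, 2.5 equiv, −78 → 0 °C) to the ring-opened aldehyde carboxylate, followed by acidification, gives the diaryl lactone F4 as a mixture of epimers at the lactone benzylic carbon. That centre is erased when F4 is hydrogenolysed under the conditions of step 5 to give 11.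

Step 5. Hydrogenolysis may run on to cleave the C2–O1 benzylic ether of the tetrahydrofuran, or may stall after debenzylation with the lactone C–O bond intact. The fallback sets out from 10 and returns at 12. Reduction of 10 with LiAlH4 (THF, 0 °C) gives the diol F5. Acetylation (Ac2O, pyridine) gives the diacetate F6, in which the benzylic oxygen is an acyclic acetate that should be cleaved under much milder hydrogenolysis (H2, 10% Pd/C, EtOAc, rt, short time) together with the O-benzyl groups, giving the monoacetate F7. Methanolysis (K2CO3, MeOH) then gives 12.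

Step 7. The alkoxyphosphonium ion of the hindered primary alcohol may be intercepted by phenoxide oxygen (aryl ether formation, oligomers), or activation may be sluggish. The fallback sets out from 12 and returns at 14. Phenol-selective acetylation (Ac2O, aq. NaOH, 0 °C) gives the di-O-acetate F8. Mitsunobu esterification of F8 with commercial (E)-4-acetoxycinnamic acid (PPh3, DIAD, THF), now with no free phenol present, gives the triacetate F9. Chemoselective cleavage of the three aryl acetates (NH4OAc, aq. MeOH, rt), which leaves the alkyl cinnamate intact, gives 14.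

## Further compounds

F1 | step 4 | (3R,3aS,6R,6aR)-6-[4-(benzyloxy)-3-methoxyphenyl]-3-{[(1R,2S,5R)-2-isopropyl-5-methylcyclohexyl]oxy}tetrahydro-1H,3H-furo[3,4-c]furan-1-one | O=C1O[C@@H](O[C@@H]2C[C@H](C)CC[C@H]2C(C)C)[C@@H]2CO[C@@H](c3ccc(OCc4ccccc4)c(OC)c3)[C@H]12
F2 | step 4 | (3aS,6R,6aR)-6-[4-(benzyloxy)-3-methoxyphenyl]-3-hydroxytetrahydro-1H,3H-furo[3,4-c]furan-1-one (anomers at C3) | O=C1OC(O)[C@@H]2CO[C@@H](c3ccc(OCc4ccccc4)c(OC)c3)[C@H]12
F3 | step 4 | [4-(benzyloxy)-3-methoxyphenyl]magnesium bromide | COc1cc([Mg]Br)ccc1OCc1ccccc1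
F4 | step 4 | (3aS,6R,6aR)-3,6-bis[4-(benzyloxy)-3-methoxyphenyl]tetrahydro-1H,3H-furo[3,4-c]furan-1-one (epimers at C3) | O=C1OC(c2ccc(OCc3ccccc3)c(OC)c2)[C@@H]2CO[C@@H](c3ccc(OCc4ccccc4)c(OC)c3)[C@H]12
F5 | step 5 | [(2R,3S,4S)-2-[4-(benzyloxy)-3-methoxyphenyl]-4-{(R)-[4-(benzyloxy)-3-methoxyphenyl](hydroxy)methyl}tetrahydrofuran-3-yl]methanol | O[C@@H](c1ccc(OCc2ccccc2)c(OC)c1)[C@@H]1CO[C@@H](c2ccc(OCc3ccccc3)c(OC)c2)[C@@H]1CO
F6 | step 5 | diacetate of F5, [(2R,3S,4S)-4-{(R)-acetoxy[4-(benzyloxy)-3-methoxyphenyl]methyl}-2-[4-(benzyloxy)-3-methoxyphenyl]tetrahydrofuran-3-yl]methyl acetate | CC(=O)O[C@@H](c1ccc(OCc2ccccc2)c(OC)c1)[C@@H]1CO[C@@H](c2ccc(OCc3ccccc3)c(OC)c2)[C@@H]1COC(C)=O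
F7 | step 5 | [(2R,3S,4S)-2-(4-hydroxy-3-methoxyphenyl)-4-(4-hydroxy-3-methoxybenzyl)tetrahydrofuran-3-yl]methyl acetate | COc1cc(C[C@@H]2CO[C@@H](c3ccc(O)c(OC)c3)[C@@H]2COC(C)=O)ccc1O
F8 | step 7 | (2R,3S,4S)-lariciresinol di-O-acetate (both phenols acetylated) | COc1cc(C[C@@H]2CO[C@@H](c3ccc(OC(C)=O)c(OC)c3)[C@@H]2CO)ccc1OC(C)=O
F9 | step 7 | tri-O-acetate of 14 (all three phenols acetylated) | COc1cc(C[C@@H]2CO[C@@H](c3ccc(OC(C)=O)c(OC)c3)[C@@H]2COC(=O)/C=C/c2ccc(OC(C)=O)cc2)ccc1OC(C)=O
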